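A closed, stirred vessel at constant volume and temperature holds electrophile, protonated nucleophile, free base and protic impurity.

| flask | electrophile | free base | protonated nucleophile | protic impurity | remark | time |
|---|---|---|---|---|---|---|
| south | 0.60 M | 1.2 M | 1.26 M | 1.2 M | run made earlier |  |
| flask | 1.2 M | 1.20 M | 1.26 M | 1.20 M |  | 30 h |

south run (percent of the electrophile charged)

| time / h | electrophile / % | product / % |
|---|---|---|
| 6.00 | 55.4 | 48.5 |
| 12.0 | 43.6 | 54.6 |
| 20.0 | 38.9 | 60.1 |
| 25.0 | 38.6 | 59.5 |
| 30.0 | 37.2 | 61.3 |

(each reading ± 1 percentage point)

1. part of the electrophile that has reacted at 30 h
2. share of the unused nucleophile that is free and not bound as protonated nucleophile, at 30 h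

All nucleophile in the vessel comes from the protonated nucleophile charged, so the pool of nucleophile is taken as that whole charge, 1.26 M in the south run. Follow one nucleophile molecule: at a fork it either meets electrophile and gives product, or is lost to protic impurity. The south readings stand nearly flat from 20.0 h, and this reckoning assumes, though flat readings do not prove it, that the pool is spent by the last reading: 0.368 M in product and the rest in impurity. Those assumed odds, divided by the charge ratio of electrophile to impurity, give w = 0.824, the fork weight, a selectivity factor. Nucleophile still unused at that reading, free or bound, would make w larger.

The bench rule splits the pool at odds of w times the charge ratio. In this flask the ratio is 1.00, so 45.2% of the pool reaches electrophile, and this reckoning gives c = 47.4%. The rule assumes that the charge ratio hardly drifts, and it fails as the pool nears the sum of both charges. That pool-to-sum ratio is 0.700 in the south run and half in this flask.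

The forecast gives 42%, less than this reckoning, and 25% free, from “Counting proton sites with similar acidities”.

The flask gives c = 47.6% and a free share of 9.15%.

    acid set free + free base ⇌ salt of the base, settled at all times (K = 19000 M⁻¹)
    nucleophile + protic impurity → quenched reagent (k = 0.00330 M⁻¹ min⁻¹)
    electrophile + nucleophile → acid set free + product (k = 0.00380 M⁻¹ min⁻¹)
    nucleophile + acid set free ⇌ protonated nucleophile, settled at all times (K = 21.0 M⁻¹)

At 30.0 h this flask holds 0.571 M of product against 0.515 M of quenched reagent, odds of 1.11, above w. The neighbour flask, charged with 0.32 M of protonated nucleophile, has that charge as its pool, less than its free base. The same share of the pool gives c = 12.1% there. The neighbour flask reaches 14.2%, with 0.170 M of product against 0.150 M of quenched reagent, odds of 1.14.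

All runs were generated by integration for an exercise; noise was put on by code.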